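If ring grows in proportion to the activated form, and that form holds no more than the smaller charge of substrate and activator (the limiting reagent of activation), the rate integrates in closed form to an estimated cap on ring: a rate constant k, times the smaller charge, times the time.

| setting | elm | oak | Saturday's | Wednesday's | Sunday's |
|---|---|---|---|---|---|
| substrate | 0.068 M | 0.21 M | 0.080 M | 0.15 M | 0.30 M |
| activator | 0.101 M | 0.101 M | 0.101 M | 0.101 M | 0.101 M |
| remark | run made earlier | run made earlier |  |  |  |
| time |  |  | 25 h | 25 h | 25 h |

- elm (time / h: ring / %): 6.00: 2.6; 12.0: 4.7; 20.0: 8.2; 25.0: 10.3
- oak (time / h: ring / %): 6.00: 1.4; 12.0: 3.1; 20.0: 4.2; 25.0: 4.2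

(readings scatter by 0.5 percentage points)

- percentages count the substrate that a species holds: one open dimer counts as two
- steps that have been proposed: substrate + activator -> activated form; activated form -> ring; substrate + activated form -> open dimer; ring <-> isomer of the product
- "hardly changes" means that all values lie within two and a half points (for a concentration: within two and a half percent of the largest)

1. [ring] at the end for Saturday's, Wednesday's, Sunday's, in this order
2. how that number moves from the first to the last of them (falls, then rises / falls all the way / rises all the way / rises, then falls / hardly changes)

The elm run, with substrate under activator, climbs nearly straight, so I read k as its last yield over its time, 0.00412 h⁻¹. Saturday's cap, k times the smaller charge times the time, is then 0.00824 M, and for Wednesday's and Sunday's, where activator is the smaller charge, it is 0.0104 M. The oak reading at 25.0 h is 0.00882 M, under its cap of 0.0104 M and above Saturday's cap, though that is one reading with a scatter of 0.5 percentage points. Oak's substrate charge lies between Wednesday's and Sunday's, so I expect Wednesday's ring at or above oak's and Sunday's below it: up, then down.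

The forecast reads 0.0081 M, 0.0095 M and 0.0065 M, rises, then falls, and says: “Leftover substrate is evidently eating the activated form to give open dimer”.

The flasks give 0.00782 M, 0.00915 M and 0.00687 M: rises, then falls.

    substrate + activator → activated form (k = 2.14 × 10⁻⁴ M⁻¹ s⁻¹)
    activated form → ring (k = 1.74 × 10⁻⁵ s⁻¹)
    substrate + activated form → open dimer (k = 2.88 × 10⁻⁴ M⁻¹ s⁻¹)
    ring ⇌ isomer of the product (K = 2.40, k = 1.72 × 10⁻⁴ s⁻¹)

In Saturday's, the forward half-life of ring going to isomer of the product, 1.1 h, is shorter than the 11 h of the activated form making ring and short against the 25 h of the run; at the end that flask holds 20.5% as isomer beside 9.77% as ring, and k, a net slope, is smaller than the making constant of 0.0626 h⁻¹. Against its cap, ring ends at 94.9% in Saturday's and lower, at 66.1%, in Sunday's, where 47.4% of the substrate charged stands as open dimer.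

The data stem from a simulated flask for substances that don't exist.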